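**Retrosynthetic overview**
1. Caruifolin B ⇐ lactone-free absinthin-type dimer 16; the last steps turn the norbornene C3′=C4′ into the ketone and each isopropenyl/6-OH pair into an α-methyl γ-lactone.
2. 16 ⇐ Diels–Alder dimerisation of the 10-hydroxyguaia-2,4-diene 15 (norbornane formed last among the carbocycles).
3. 15 ⇐ key step: acid-triggered hydrative ring expansion (cyclopropylcarbinyl → homoallyl cation, six → seven) of tricyclic carbinol 12, made by gold-catalysed 1,5-enyne cycloisomerisation of 11.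
4. 11 ⇐ propargyl and acetyl units added (via enol triflate 6) to silyloxy-dihydrocarvone 5 ⇐ Rubottom oxidation of dihydrocarvone 3 ⇐ rhodium-catalysed asymmetric 1,4-addition to 6-methylcyclohexenone 1.
5. Ring order: six-membered ring (bought) → cyclopentene + cyclopropane → seven-membered ring → norbornane → two lactones.

Assumption: the epimerisable α-carbonyl centres of the natural product (C4′, C11, C11′) are the thermodynamically preferred ones; guaiane numbering (primes = diene-derived unit) is used in the explanations.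

**Step 1**
Reactants: 1 6-methylcyclohex-2-en-1-one (racemic); 2 potassium trifluoro(prop-1-en-2-yl)borate
Product: 3 (5R)-2-methyl-5-(prop-1-en-2-yl)cyclohexan-1-one (dihydrocarvone; C2 epimers)
Conditions: [Rh(cod)2]PF6 (3 mol %), (R)-BINAP, toluene/H2O, 105 °C
Reagents that add atoms: none
Why: Hayashi–Miyaura rhodium-catalysed asymmetric 1,4-addition; the (R)-BINAP complex delivers the alkenyl group to one enone face and sets C5 (R) (future C7), while the C2 methyl centre stays a mixture that is erased when C2 becomes sp2 in step 3.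

**Step 2**
Reactants: 3 (5R)-2-methyl-5-(prop-1-en-2-yl)cyclohexan-1-one
Product: 5 (2S,3S)-2-[(tert-butyldimethylsilyl)oxy]-6-methyl-3-(prop-1-en-2-yl)cyclohexan-1-one, via silyl enol ether 4 (not isolated)
Conditions: LiN(i-Pr)2, THF, −78 °C; t-BuMe2SiOTf; then mCPBA, CH2Cl2, −20 °C
Reagents that add atoms: tert-butyldimethylsilyl trifluoromethanesulfonate CC(C)(C)[Si](C)(C)OS(=O)(=O)C(F)(F)F; 3-chloroperbenzoic acid OOC(=O)c1cccc(Cl)c1
Why: Kinetic enolisation on the less substituted side followed by Rubottom oxidation; the peracid attacks the electron-rich enol ether (much faster than the isopropenyl group) anti to the neighbouring isopropenyl substituent and 1,4-silyl migration gives the trans α-silyloxy ketone (future 6α-oxygen).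

**Step 3**
Reactants: 5 (2S,3S)-2-[(tert-butyldimethylsilyl)oxy]-6-methyl-3-(prop-1-en-2-yl)cyclohexan-1-one
Product: 6 (5S,6S)-6-[(tert-butyldimethylsilyl)oxy]-2-methyl-5-(prop-1-en-2-yl)cyclohex-1-en-1-yl trifluoromethanesulfonate
Conditions: KN(SiMe3)2, THF, −78 °C; PhNTf2, −78 → 0 °C
Reagents that add atoms: N-phenylbis(trifluoromethanesulfonimide) O=S(=O)(N(c1ccccc1)S(=O)(=O)C(F)(F)F)C(F)(F)F
Why: Enol triflate formation; the base removes the methyl-bearing α-hydrogen (the α-silyloxy C–H is kinetically less acidic and more hindered), so both methyl epimers converge on the tetrasubstituted enol triflate and no stereocentre is formed.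

**Step 4**
Reactants: 6 (5S,6S)-6-[(tert-butyldimethylsilyl)oxy]-2-methyl-5-(prop-1-en-2-yl)cyclohex-1-en-1-yl trifluoromethanesulfonate; 7 butyl vinyl ether
Product: 9 1-[(5S,6S)-6-[(tert-butyldimethylsilyl)oxy]-2-methyl-5-(prop-1-en-2-yl)cyclohex-1-en-1-yl]ethan-1-one, via butoxydiene 8 (not isolated)
Conditions: Pd(OAc)2 (5 mol %), dppp, Et3N, DMF, 80 °C; then 1 M HCl, THF, 0 °C
Reagents that add atoms: water O
Why: Heck reaction of the vinyl triflate at the α-carbon of the electron-rich vinyl ether (cationic vinylpalladium, bidentate phosphine) and hydrolysis of the resulting 2-alkoxydiene, a standard acetylation of vinyl triflates; no stereocentre is formed.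

**Step 5**
Reactants: 9 1-[(5S,6S)-6-[(tert-butyldimethylsilyl)oxy]-2-methyl-5-(prop-1-en-2-yl)cyclohex-1-en-1-yl]ethan-1-one; 10 3-bromoprop-1-yne
Product: 11 (2R)-2-[(5S,6S)-6-[(tert-butyldimethylsilyl)oxy]-2-methyl-5-(prop-1-en-2-yl)cyclohex-1-en-1-yl]pent-4-yn-2-ol (major carbinol epimer)
Conditions: Zn, THF/sat. aq NH4Cl, 0 °C → rt
Reagents that add atoms: none
Why: Zinc Barbier propargylation gives the homopropargylic tertiary alcohol; A(1,2) strain holds the silyloxy group pseudoaxial, so the nucleophile should attack the twisted acetyl group from the opposite (β) side to give mainly the (2R) carbinol with its propargyl arm on the β face (this centre is destroyed in step 6).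

**Step 6**
Reactants: 11 (2R)-2-[(5S,6S)-6-[(tert-butyldimethylsilyl)oxy]-2-methyl-5-(prop-1-en-2-yl)cyclohex-1-en-1-yl]pent-4-yn-2-ol
Product: 13 (4S,5S,8S,8aS)-4-[(tert-butyldimethylsilyl)oxy]-3,8-dimethyl-5-(prop-1-en-2-yl)-4,5,6,7,8,8a-hexahydroazulen-8-ol, via tricyclic carbinol 12 (not isolated)
Conditions: (t-Bu)2(biphenyl-2-yl)PAu(NCMe)SbF6 (2 mol %), CH2Cl2, 0 °C; then THF/H2O, PPTS (10 mol %), 0 °C, 15 min; used at once
Reagents that add atoms: water O
Why: Proposed new method: cationic monovalent gold effects the known 1,5-enyne cycloisomerisation (the tetrasubstituted alkene attacks the gold–alkyne on the face anti to the pseudoaxial silyloxy group, then 1,2-H shift) to the bicyclo[3.1.0]hexene carbinol 12; mild acid then ionises its tertiary allylic, cyclopropylcarbinyl C4–OH to a bicyclo[3.1.0]hexenyl cation whose charge sits on the methyl-bearing terminus C4, so the adjacent C5–C10 cyclopropane bond (also a cyclohexane bond) breaks with backside capture of water at C10, which expands the six-membered ring to the seven-membered one, forms the cyclopentadiene and sets C10 (S), while the 8aS centre (C1) formed here is labile and is reset in step 7; closest known chemistry is the Julia cyclopropylcarbinyl → homoallyl rearrangement and the water-capture step of the cross-conjugated cyclohexadienone photorearrangement, but this ground-state hydrative ring expansion has not been described.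

**Step 7**
Reactants: 13 (4S,5S,8S,8aS)-4-[(tert-butyldimethylsilyl)oxy]-3,8-dimethyl-5-(prop-1-en-2-yl)-4,5,6,7,8,8a-hexahydroazulen-8-ol (two molecules)
Product: 16 lactone-free absinthin-type Diels–Alder dimer, via diol diene 14 (not isolated), via 8aR diene tautomer 15 (not isolated)
Conditions: Bu4NF/AcOH (1:1), THF, 0 °C; work-up, concentrate; neat, Ar, dark, 30 °C, 7 d
Reagents that add atoms: none
Why: Fluoride desilylation, then thermal Diels–Alder dimerisation by analogy with the absinthin series; suprafacial [1,5]-H shifts equilibrate the cyclopentadiene tautomers and C1 epimers, and the 1α-H tautomer 15 reacts, its C2=C3 bond adding endo to the 2,4-diene of a second molecule, both on the face of H-1 (anti to the C1–C10 bond) with the unhindered termini C2 and C2′ joined, which sets C1, C2, C3, C1′, C2′ and C5′.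

**Step 8**
Reactants: 16 lactone-free absinthin-type Diels–Alder dimer
Product: 17 heptaol (3′-exo-hydroxy; both isopropenyl groups as 1-hydroxypropan-2-yl)
Conditions: BH3·THF (excess), THF, 0 °C → rt; then NaOH, H2O2, 0 °C
Reagents that add atoms: hydrogen peroxide OO
Why: Hydroboration–oxidation; borane adds anti-Markovnikov to both isopropenyl groups and to the strained trisubstituted norbornene (boron at C3′, probably exo), the hindered tetrasubstituted C4=C5 alkene is expected to survive and no lactone is yet present to be reduced; C11, C11′, C3′ and C4′ formed here are not final (step 10).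

**Step 9**
Reactants: 17 heptaol
Product: 18 3′-hydroxy-3′,4′-dihydroabsinthin (bis-lactone; C11/C11′ epimers, 4′-methyl endo)
Conditions: TEMPO (0.2 equiv), PhI(OAc)2 (4.5 equiv), CH2Cl2, rt
Reagents that add atoms: none
Why: TEMPO/PhI(OAc)2 oxidative lactonisation; the oxoammonium salt oxidises the two primary alcohols selectively, the aldehydes close onto the 6- and 6′-hydroxyls and the lactols are oxidised on to the trans-fused γ-lactones, whose ring fusion is fixed by C6/C7.

**Step 10**
Reactants: 18 3′-hydroxy-3′,4′-dihydroabsinthin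
Product: 19 caruifolin B
Conditions: Dess–Martin periodinane, CH2Cl2, rt; then DBU (cat.), toluene, 40 °C
Reagents that add atoms: none
Why: Dess–Martin oxidation of the C3′ alcohol, then DBU enolisation equilibrates the three epimerisable α-carbonyl centres to the expected stable arrangement, C4′ methyl exo (relieving the endo clash with C4/C15 of the fused cyclopentene) and 11α/11′α-methyl lactones (methyl trans to C8), while bridgehead C2′ cannot enolise.

**Compound list**
1 | 6-methylcyclohex-2-en-1-one (racemic) | CC1CCC=CC1=O | starting material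
2 | potassium trifluoro(prop-1-en-2-yl)borate | CC(=C)[B-](F)(F)F.[K+] | starting material
3 | (5R)-2-methyl-5-(prop-1-en-2-yl)cyclohexan-1-one (C2 epimers) | CC1CC[C@H](CC1=O)C(C)=C | intermediate
4 | tert-butyldimethyl{[(3R)-6-methyl-3-(prop-1-en-2-yl)cyclohex-1-en-1-yl]oxy}silane (C6 epimers) | CC1CC[C@@H](C(C)=C)C=C1O[Si](C)(C)C(C)(C)C | intermediate
5 | (2S,3S)-2-[(tert-butyldimethylsilyl)oxy]-6-methyl-3-(prop-1-en-2-yl)cyclohexan-1-one (C6 epimers) | CC1CC[C@@H](C(C)=C)[C@H](O[Si](C)(C)C(C)(C)C)C1=O | intermediate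
6 | (5S,6S)-6-[(tert-butyldimethylsilyl)oxy]-2-methyl-5-(prop-1-en-2-yl)cyclohex-1-en-1-yl trifluoromethanesulfonate | CC1=C(OS(=O)(=O)C(F)(F)F)[C@@H](O[Si](C)(C)C(C)(C)C)[C@H](C(C)=C)CC1 | intermediate
7 | butyl vinyl ether | C=COCCCC | starting material
8 | {[(1S,6S)-2-(1-butoxyethenyl)-3-methyl-6-(prop-1-en-2-yl)cyclohex-2-en-1-yl]oxy}(tert-butyl)dimethylsilane | CCCCOC(=C)C1=C(C)CC[C@@H](C(C)=C)[C@@H]1O[Si](C)(C)C(C)(C)C | intermediate
9 | 1-[(5S,6S)-6-[(tert-butyldimethylsilyl)oxy]-2-methyl-5-(prop-1-en-2-yl)cyclohex-1-en-1-yl]ethan-1-one | CC(=O)C1=C(C)CC[C@@H](C(C)=C)[C@@H]1O[Si](C)(C)C(C)(C)C | intermediate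
10 | 3-bromoprop-1-yne (propargyl bromide) | C#CCBr | starting material
11 | (2R)-2-[(5S,6S)-6-[(tert-butyldimethylsilyl)oxy]-2-methyl-5-(prop-1-en-2-yl)cyclohex-1-en-1-yl]pent-4-yn-2-ol | C#CC[C@@](C)(O)C1=C(C)CC[C@@H](C(C)=C)[C@@H]1O[Si](C)(C)C(C)(C)C | intermediate
12 | 7-[(tert-butyldimethylsilyl)oxy]-1,5-dimethyl-8-(prop-1-en-2-yl)tricyclo[4.4.0.0(2,6)]dec-3-en-5-ol, cyclopropane on the face anti to the silyloxy group | C[C@@]1(O)C=C[C@H]2[C@@]13[C@@H](O[Si](C)(C)C(C)(C)C)[C@H](C(C)=C)CC[C@]23C | intermediate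
13 | (4S,5S,8S,8aS)-4-[(tert-butyldimethylsilyl)oxy]-3,8-dimethyl-5-(prop-1-en-2-yl)-4,5,6,7,8,8a-hexahydroazulen-8-ol | CC1=C2[C@@H](O[Si](C)(C)C(C)(C)C)[C@H](C(C)=C)CC[C@](C)(O)[C@H]2C=C1 | intermediate
14 | (4S,5S,8S,8aS)-3,8-dimethyl-5-(prop-1-en-2-yl)-4,5,6,7,8,8a-hexahydroazulene-4,8-diol | CC1=C2[C@@H](O)[C@H](C(C)=C)CC[C@](C)(O)[C@H]2C=C1 | intermediate
15 | (4S,5S,8S,8aR)-3,8-dimethyl-5-(prop-1-en-2-yl)-4,5,6,7,8,8a-hexahydroazulene-4,8-diol (1α-H tautomer) | CC1=C2[C@@H](O)[C@H](C(C)=C)CC[C@](C)(O)[C@@H]2C=C1 | intermediate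
16 | lactone-free absinthin-type dimer: endo [4+2] adduct of two molecules of 15, bonds C2–C2′ and C3–C5′, alkenes C3′=C4′ and C4=C5, 1αH, 1′αH, 2βH, 3βH, 2′βH, 6α,6′α,10β,10′β-tetraol, 7β,7′β-di(prop-1-en-2-yl) | CC1=C2[C@@H](O)[C@H](C(C)=C)CC[C@](C)(O)[C@@H]2[C@H]2[C@H]3C=C(C)[C@]4([C@@H]3[C@@](C)(O)CC[C@@H](C(C)=C)[C@@H]4O)[C@@H]12 | intermediate
17 | heptaol: 16 with 3′-exo-OH, 4′-H (methyl endo) and both side chains as 1-hydroxypropan-2-yl (C11/C11′ epimers) | CC1=C2[C@@H](O)[C@H](C(C)CO)CC[C@](C)(O)[C@@H]2[C@H]2[C@H]3[C@H](O)[C@@H](C)[C@]4([C@@H]3[C@@](C)(O)CC[C@@H](C(C)CO)[C@@H]4O)[C@@H]12 | intermediate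
18 | 3′-exo-hydroxy-3′,4′-dihydroabsinthin, 4′-methyl endo, 6α,12- and 6′α,12′-olides (C11/C11′ epimers) | CC1=C2[C@H]3OC(=O)C(C)[C@@H]3CC[C@](C)(O)[C@@H]2[C@H]2[C@H]3[C@H](O)[C@@H](C)[C@]4([C@@H]3[C@@](C)(O)CC[C@H]3C(C)C(=O)O[C@@H]34)[C@@H]12 | intermediate
19 | caruifolin B | CC1=C2[C@H]3OC(=O)[C@@H](C)[C@@H]3CC[C@](C)(O)[C@@H]2[C@H]2[C@H]3C(=O)[C@H](C)[C@]4([C@@H]3[C@@](C)(O)CC[C@H]3[C@H](C)C(=O)O[C@@H]34)[C@@H]12 | target

**Totals**
Total steps: 10. Longest linear sequence: 10 steps (1 → 19).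

**Steps most likely to fail**

Step 6, the proposed hydrative ring expansion. The cation may instead lose H-1 to give the fulvene, be captured to a spiro product, or form on the wrong face. The fallback uses known chemistry only; it sets out from 5 and returns at 13. Robinson annulation of 5 with pent-1-en-3-one (KOH, EtOH) gives 6α-silyloxy-10-epi-eudesma-4,11-dien-3-one F1, the new bond forming anti to the silyloxy group as in the 10-epi-α-cyperone series. DDQ (dioxane, 100 °C) gives 6α-silyloxy-10-epi-eudesma-1,4,11-trien-3-one F2. Irradiation (Hg lamp, Pyrex, AcOH/H2O, 20 °C) effects the classical cross-conjugated dienone photorearrangement to 10β-hydroxy-6α-silyloxy-1βH-guaia-4,11-dien-3-one F3. KN(SiMe3)2/PhNTf2 gives the guaia-2,4,11-trien-3-yl triflate F4, and Pd(OAc)2, PPh3, Bu3N, HCO2H reduces it to 13.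

Step 3, the regioselective enol triflate. Enolisation could go toward the silyloxy carbon. The fallback sets out from 5 and returns at 9. HC≡CMgBr/CeCl3 (THF, −78 °C) gives the 1-ethynylcyclohexanol F5; Burgess reagent (benzene, 50 °C) dehydrates it to the conjugated enyne F6; Ph3PAuNTf2 (cat.) in MeOH/H2O hydrates the alkyne to 9.

Step 5, control of the carbinol centre that steers the face of the cyclisation. The fallback removes that centre; it sets out from 6 and returns at 13. 2-Bromopent-1-en-4-yne F7 (from 2,3-dibromopropene, HC≡CMgBr, CuBr) is converted to its zinc reagent and coupled with 6 (Pd(PPh3)4) to give the dienyne F8. The same gold catalyst gives the 4-methylene tricycle F9, and PPTS in wet THF protonates its exocyclic methylene to the same cation, giving 13.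

**Further compounds**
F1 | step 6 | 6α-[(tert-butyldimethylsilyl)oxy]-10-epi-eudesma-4,11-dien-3-one | CC1=C2[C@@H](O[Si](C)(C)C(C)(C)C)[C@H](C(C)=C)CC[C@]2(C)CCC1=O
F2 | step 6 | 6α-[(tert-butyldimethylsilyl)oxy]-10-epi-eudesma-1,4,11-trien-3-one | CC1=C2[C@@H](O[Si](C)(C)C(C)(C)C)[C@H](C(C)=C)CC[C@]2(C)C=CC1=O
F3 | step 6 | 10β-hydroxy-6α-[(tert-butyldimethylsilyl)oxy]-1βH-guaia-4,11-dien-3-one | CC1=C2[C@@H](O[Si](C)(C)C(C)(C)C)[C@H](C(C)=C)CC[C@](C)(O)[C@H]2CC1=O
F4 | step 6 | 10β-hydroxy-6α-[(tert-butyldimethylsilyl)oxy]-1βH-guaia-2,4,11-trien-3-yl trifluoromethanesulfonate | CC1=C2[C@@H](O[Si](C)(C)C(C)(C)C)[C@H](C(C)=C)CC[C@](C)(O)[C@H]2C=C1OS(=O)(=O)C(F)(F)F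
F5 | step 3 | (2S,3S)-2-[(tert-butyldimethylsilyl)oxy]-1-ethynyl-6-methyl-3-(prop-1-en-2-yl)cyclohexan-1-ol | CC1CC[C@@H](C(C)=C)[C@H](O[Si](C)(C)C(C)(C)C)C1(O)C#C
F6 | step 3 | tert-butyl{[(1S,6S)-2-ethynyl-3-methyl-6-(prop-1-en-2-yl)cyclohex-2-en-1-yl]oxy}dimethylsilane | C#CC1=C(C)CC[C@@H](C(C)=C)[C@@H]1O[Si](C)(C)C(C)(C)C
F7 | step 5 | 2-bromopent-1-en-4-yne | C#CCC(Br)=C
F8 | step 5 | tert-butyldimethyl{[(1S,6S)-3-methyl-2-(pent-1-en-4-yn-2-yl)-6-(prop-1-en-2-yl)cyclohex-2-en-1-yl]oxy}silane | C#CCC(=C)C1=C(C)CC[C@@H](C(C)=C)[C@@H]1O[Si](C)(C)C(C)(C)C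
F9 | step 5 | 7-[(tert-butyldimethylsilyl)oxy]-1-methyl-5-methylidene-8-(prop-1-en-2-yl)tricyclo[4.4.0.0(2,6)]dec-3-ene | C=C1C=C[C@H]2[C@@]13[C@@H](O[Si](C)(C)C(C)(C)C)[C@H](C(C)=C)CC[C@]23C
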